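**Retrosynthetic overview**

1. Ring names: A = methyl salicylate ring, B = central ring of the diaryl ether, C = benzo ring of the indenone, D = its five-membered enone ring (C1 = carbonyl, C2, C3, C3a, C4 to C7, C7a), E = orcinol ring on C3. The last step removes five benzyl ethers.
2. Key disconnection: the C2–ring B bond and the C2=C3 bond are cut together. C2 becomes the diazo carbon of a diazomethyl ketone on C7a, C3 the diaryl ketone on C3a, and ring B an aryldifluoroborane. In the forward sense this is formal insertion of C2 into the ring B–boron bond with loss of N2, followed by aldol condensation.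
3. Enabling feature: in ring D the single carbon C2 bridges two acyl-level carbons, C1 and C3, which sit ortho to each other on ring C (at C7a and C3a). C2 can therefore enter as a carbenoid carbon that takes ring B from boron and so becomes the enolate that closes on C3. The C3 oxygen then leaves easily, because C3 is doubly benzylic and flanked by the two ortho oxygens of ring E.
4. Ring C is built from open-chain pieces. A Diels–Alder reaction with aromatisation, between a 1,1,3-trioxygenated diene and the acetylenic keto ester of ring E, sets 4-OH, 6-OMe, the aroyl group and the carboxyl carbon at once.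
5. Rings A and B are joined by SNAr of a symmetric ring A resorcylate on a 2-fluorobenzaldehyde, then Baeyer–Villiger oxidation (CHO to OH), then Br to BF3K. Order of ring formation: C (step 5), then D (step 15). Rings A, B and E come from purchased arenes.

Key step: step 15

Remark: the target has no stereocentre and its SMILES carries no axis descriptor, so the hindered aryl–C2 and aryl–C3 axes are treated as configurationally undefined and no stereocontrol is planned.

**Route**

Step 1
Reactants: 1 2,6-dihydroxy-4-methylbenzaldehyde (atranol)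
Product: 2 2,6-bis(benzyloxy)-4-methylbenzaldehyde
Conditions: BnBr, K2CO3, DMF, 60 °C
Reagents that add atoms: benzyl bromide, BrCc1ccccc1
Why: Williamson ether synthesis in a dipolar aprotic solvent should alkylate both hydrogen-bonded phenols, and benzyl is chosen because it survives base, acid chloride formation and boron Lewis acids of moderate strength.

Step 2
Reactants: 2 2,6-bis(benzyloxy)-4-methylbenzaldehyde, 3 methyl propiolate
Product: 5 methyl 4-[2,6-bis(benzyloxy)-4-methylphenyl]-4-hydroxybut-2-ynoate (racemic), via lithium acetylide 4 (not isolated)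
Conditions: LiN(iPr)2, THF, −78 °C; then 2, −78 °C; AcOH quench
Reagents that add atoms: none
Why: This is a 1,2-addition of a lithium acetylide to an aldehyde, run at −78 °C so that the ester-bearing acetylide does not self-condense, and the new carbinol stereocentre forms as a racemate that step 3 erases.

Step 3
Reactants: 5 methyl 4-[2,6-bis(benzyloxy)-4-methylphenyl]-4-hydroxybut-2-ynoate
Product: 6 methyl 4-[2,6-bis(benzyloxy)-4-methylphenyl]-4-oxobut-2-ynoate
Conditions: Dess–Martin periodinane, CH2Cl2, 0 → 23 °C
Reagents that add atoms: none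
Why: Hypervalent iodine oxidation of a benzylic propargylic alcohol runs under neutral, nucleophile-free conditions, which should spare the very electrophilic acetylenic keto ester.

Step 4
Reactants: 7 methyl (E)-3-methoxybut-2-enoate
Product: 9 1,3-dimethoxy-1-(trimethylsilyloxy)buta-1,3-diene (ketene acetal geometry not defined, both isomers converge in step 5), via lithium dienolate 8 (not isolated)
Conditions: LiN(iPr)2, THF, −78 °C; Me3SiCl, −78 → 0 °C
Reagents that add atoms: chlorotrimethylsilane, C[Si](C)(C)Cl
Why: γ-Deprotonation of the β-methoxy enoate followed by O-silylation of the dienolate (silyl ketene acetal formation) should give the 1,1,3-trioxygenated diene.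

Step 5
Reactants: 6 methyl 4-[2,6-bis(benzyloxy)-4-methylphenyl]-4-oxobut-2-ynoate, 9 1,3-dimethoxy-1-(trimethylsilyloxy)buta-1,3-diene
Product: 11 methyl 2-[2,6-bis(benzyloxy)-4-methylbenzoyl]-3-hydroxy-5-methoxybenzoate, via cycloadduct 10 (not isolated)
Conditions: toluene, 23 → 80 °C; then 1 M HCl, THF, 23 °C
Reagents that add atoms: none
Why: In this Diels–Alder reaction with aromatisation the nucleophilic CH2 terminus of 9 should bond to the alkyne carbon β to the ketone (the stronger acceptor, twisted out of conjugation with ring E), so the ketene acetal carbon ends next to the aroyl group and loss of methanol and of the silyl group delivers ring C with the free OH, the OMe, the aroyl group and the ester already in place.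

Step 6
Reactants: 11 methyl 2-[2,6-bis(benzyloxy)-4-methylbenzoyl]-3-hydroxy-5-methoxybenzoate
Product: 12 methyl 3-(benzyloxy)-2-[2,6-bis(benzyloxy)-4-methylbenzoyl]-5-methoxybenzoate
Conditions: BnBr, K2CO3, DMF, 50 °C
Reagents that add atoms: benzyl bromide, BrCc1ccccc1
Why: Williamson ether synthesis caps the only free phenol, which would otherwise be methylated by diazomethane and would protonate the boron enolate later.

Step 7
Reactants: 12 methyl 3-(benzyloxy)-2-[2,6-bis(benzyloxy)-4-methylbenzoyl]-5-methoxybenzoate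
Product: 13 3-(benzyloxy)-2-[2,6-bis(benzyloxy)-4-methylbenzoyl]-5-methoxybenzoic acid
Conditions: LiOH, THF–MeOH–H2O, 60 °C; then 1 M HCl
Reagents that add atoms: lithium hydroxide, [Li+].[OH-]
Why: Saponification should cleave the ester, which has only one ortho substituent, while the non-enolisable shielded diaryl ketone and the benzyl ethers are inert to hydroxide.

Step 8
Reactants: 13 3-(benzyloxy)-2-[2,6-bis(benzyloxy)-4-methylbenzoyl]-5-methoxybenzoic acid
Product: 15 1-{3-(benzyloxy)-2-[2,6-bis(benzyloxy)-4-methylbenzoyl]-5-methoxyphenyl}-2-diazoethan-1-one, via acid chloride 14 (not isolated)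
Conditions: (COCl)2, cat. DMF, CH2Cl2, 0 → 23 °C, evaporate; CH2N2, Et3N, Et2O–THF, 0 °C
Reagents that add atoms: diazomethane, C=[N+]=[N-]
Why: Diazomethane is acylated by an acid chloride with Et3N as HCl scavenger (first stage of the Arndt–Eistert sequence), and the four ortho substituents around the diaryl ketone should disfavour closure of 14 to the cyclic pseudo chloride.

Step 9
Reactants: 16 2-bromo-1-fluoro-4-methoxybenzene
Product: 18 3-bromo-2-fluoro-5-methoxybenzaldehyde, via aryllithium 17 (not isolated)
Conditions: LiN(iPr)2, THF, −78 °C; DMF, −78 °C; 1 M HCl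
Reagents that add atoms: N,N-dimethylformamide, CN(C)C=O
Why: In this directed ortho-lithiation and formylation, fluorine is the strongest acidifying group and the bulky amide should take the open proton next to it rather than the crowded one between Br and OMe, while −78 °C suppresses aryne formation and bromine migration.

Step 10
Reactants: 18 3-bromo-2-fluoro-5-methoxybenzaldehyde, 19 methyl 2,6-dihydroxy-4-methylbenzoate
Product: 20 methyl 2-(2-bromo-6-formyl-4-methoxyphenoxy)-6-hydroxy-4-methylbenzoate
Conditions: K2CO3, DMF, 100 °C (19 in excess)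
Reagents that add atoms: none
Why: In this SNAr reaction the fluoride is activated by the ortho formyl group and the ortho bromine, the symmetry of 19 removes any question of site, and an excess of 19 should suppress double arylation.

Step 11
Reactants: 20 methyl 2-(2-bromo-6-formyl-4-methoxyphenoxy)-6-hydroxy-4-methylbenzoate
Product: 22 methyl 2-(2-bromo-6-hydroxy-4-methoxyphenoxy)-6-hydroxy-4-methylbenzoate, via aryl formate 21 (not isolated)
Conditions: mCPBA, CH2Cl2, 23 °C; then cat. K2CO3, MeOH, 0 °C
Reagents that add atoms: 3-chloroperbenzoic acid, OOC(=O)c1cccc(Cl)c1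
Why: In the Baeyer–Villiger oxidation of this 2-aryloxybenzaldehyde the oxygen-substituted aryl group should migrate in preference to hydrogen, and methanolysis of the formate in methanol keeps the ring A ester open rather than lactonised.

Step 12
Reactants: 22 methyl 2-(2-bromo-6-hydroxy-4-methoxyphenoxy)-6-hydroxy-4-methylbenzoate
Product: 23 methyl 2-(benzyloxy)-6-[2-(benzyloxy)-6-bromo-4-methoxyphenoxy]-4-methylbenzoate
Conditions: BnBr, K2CO3, DMF, 23 → 40 °C
Reagents that add atoms: benzyl bromide, BrCc1ccccc1
Why: A double Williamson ether synthesis at low temperature should let O-alkylation outrun attack of the ring B phenoxide on the ring A ester.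

Step 13
Reactants: 23 methyl 2-(benzyloxy)-6-[2-(benzyloxy)-6-bromo-4-methoxyphenoxy]-4-methylbenzoate
Product: 24 methyl 2-(benzyloxy)-6-[2-(benzyloxy)-4-methoxy-6-(4,4,5,5-tetramethyl-1,3,2-dioxaborolan-2-yl)phenoxy]-4-methylbenzoate
Conditions: B2pin2, Pd(dppf)Cl2, KOAc, 1,4-dioxane, 90 °C
Reagents that add atoms: bis(pinacolato)diboron, CC1(C)OB(OC1(C)C)B1OC(C)(C)C(C)(C)O1
Why: In the Miyaura borylation zerovalent palladium inserts into the only C–Br bond and acetate-assisted transmetalation delivers boron, at a temperature that should be too low for intramolecular C–H arylation of ring A.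

Step 14
Reactants: 24 methyl 2-(benzyloxy)-6-[2-(benzyloxy)-4-methoxy-6-(4,4,5,5-tetramethyl-1,3,2-dioxaborolan-2-yl)phenoxy]-4-methylbenzoate
Product: 25 potassium {3-(benzyloxy)-2-[3-(benzyloxy)-2-(methoxycarbonyl)-5-methylphenoxy]-5-methoxyphenyl}trifluoroborate
Conditions: KHF2, MeOH–H2O, 23 °C
Reagents that add atoms: potassium hydrogen difluoride, F.[F-].[K+]
Why: Ligand exchange of a pinacol boronate with bifluoride should give a storable salt from which a Lewis acidic dihaloborane can be released on demand.

Step 15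
Reactants: 15 1-{3-(benzyloxy)-2-[2,6-bis(benzyloxy)-4-methylbenzoyl]-5-methoxyphenyl}-2-diazoethan-1-one, 25 potassium {3-(benzyloxy)-2-[3-(benzyloxy)-2-(methoxycarbonyl)-5-methylphenoxy]-5-methoxyphenyl}trifluoroborate
Product: 29 pentabenzyl ether of ascomindone B (methyl 2-(benzyloxy)-6-(2-(benzyloxy)-6-{4-(benzyloxy)-3-[2,6-bis(benzyloxy)-4-methylphenyl]-6-methoxy-1-oxo-1H-inden-2-yl}-4-methoxyphenoxy)-4-methylbenzoate), via aryldifluoroborane 26 (not isolated), via difluoroboron enolate 27 (not isolated), via boron aldolate 28 (not isolated)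
Conditions: 25, Me3SiCl, MeCN, 23 °C, evaporate; CH2Cl2, −20 °C, slow addition of 15, → 23 °C; then BF3·OEt2, 0 → 23 °C
Reagents that add atoms: none
Why: Proposed new method: fluoride abstraction from 25 by Me3SiCl should give the Lewis acidic borane 26, to whose boron the unhindered nucleophilic diazo carbon of 15 adds, and the ate complex then loses N2 with a 1,2-shift of ring B (the only carbon ligand on boron) onto that carbon, which makes the C2–ring B bond and, once boron has moved to oxygen, the enolate 27. The closest known reaction type is the Hooz reaction of aryldihaloboranes and arylboroxines with α-diazocarbonyl compounds, whose enol borinates are known to enter aldol additions, and what is new is its use on a diazoketone that carries its own aldol acceptor, so that arylation and ring closure run in one flask. Ring D closes by a 5-(enolendo)-exo-trig aldol addition of C2 to the C3 ketone, activated by BF3·OEt2 that is added only after N2 evolution has ended; this is the same closure that operates in the classical 2,3-diarylindenone synthesis from benzylidenephthalides and arylmagnesium halides, and aldolate 28 should then ionise at the doubly benzylic C3 and lose the acidic C2–H to give the enone. The two stereocentres of 28 are transient and are erased by this elimination, so no stereocontrol is needed. The step needs boron to react at the diazo carbon and the ketone to stay untouched until C2 bears ring B, and the four ortho substituents around the C3 carbonyl should secure this by shielding it from boron and from the neutral diazo carbon, while the later enolate reaches it intramolecularly. The site of ring closure is fixed by the ortho relation of the two acyl groups on ring C, so no regioisomeric indenone can form.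

Step 16
Reactants: 29 pentabenzyl ether of ascomindone B
Product: 30 ascomindone B
Conditions: BCl3, pentamethylbenzene, CH2Cl2, −78 °C; then H2O
Reagents that add atoms: none
Why: In this Lewis acid debenzylation with a non-basic cation scavenger, BCl3 should ionise the five aryl benzyl ethers and pentamethylbenzene should trap the benzyl cations by Friedel–Crafts alkylation, while the two aryl methyl ethers (no neighbouring carbonyl for chelation), the methyl ester and the C2=C3 bond, which hydrogenolysis would endanger, should persist.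

**Compound list**

1 | 2,6-dihydroxy-4-methylbenzaldehyde (atranol) | Cc1cc(O)c(C=O)c(O)c1 | starting material
2 | 2,6-bis(benzyloxy)-4-methylbenzaldehyde | Cc1cc(OCc2ccccc2)c(C=O)c(OCc2ccccc2)c1 | intermediate
3 | methyl propiolate | C#CC(=O)OC | starting material
4 | methyl 3-lithiopropiolate | [Li]C#CC(=O)OC | intermediate
5 | methyl 4-[2,6-bis(benzyloxy)-4-methylphenyl]-4-hydroxybut-2-ynoate (racemic) | COC(=O)C#CC(O)c1c(OCc2ccccc2)cc(C)cc1OCc1ccccc1 | intermediate
6 | methyl 4-[2,6-bis(benzyloxy)-4-methylphenyl]-4-oxobut-2-ynoate | COC(=O)C#CC(=O)c1c(OCc2ccccc2)cc(C)cc1OCc1ccccc1 | intermediate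
7 | methyl (E)-3-methoxybut-2-enoate | CO/C(C)=C/C(=O)OC | starting material
8 | lithium dienolate of 7 | [Li]OC(OC)=CC(=C)OC | intermediate
9 | 1,3-dimethoxy-1-(trimethylsilyloxy)buta-1,3-diene (geometry not defined) | C=C(OC)C=C(OC)O[Si](C)(C)C | intermediate
10 | methyl 2-[2,6-bis(benzyloxy)-4-methylbenzoyl]-3,5-dimethoxy-3-(trimethylsilyloxy)cyclohexa-1,4-diene-1-carboxylate (racemic) | COC1=CC(OC)(O[Si](C)(C)C)C(C(=O)c2c(OCc3ccccc3)cc(C)cc2OCc2ccccc2)=C(C(=O)OC)C1 | intermediate
11 | methyl 2-[2,6-bis(benzyloxy)-4-methylbenzoyl]-3-hydroxy-5-methoxybenzoate | COC(=O)c1cc(OC)cc(O)c1C(=O)c1c(OCc2ccccc2)cc(C)cc1OCc1ccccc1 | intermediate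
12 | methyl 3-(benzyloxy)-2-[2,6-bis(benzyloxy)-4-methylbenzoyl]-5-methoxybenzoate | COC(=O)c1cc(OC)cc(OCc2ccccc2)c1C(=O)c1c(OCc2ccccc2)cc(C)cc1OCc1ccccc1 | intermediate
13 | 3-(benzyloxy)-2-[2,6-bis(benzyloxy)-4-methylbenzoyl]-5-methoxybenzoic acid | OC(=O)c1cc(OC)cc(OCc2ccccc2)c1C(=O)c1c(OCc2ccccc2)cc(C)cc1OCc1ccccc1 | intermediate
14 | 3-(benzyloxy)-2-[2,6-bis(benzyloxy)-4-methylbenzoyl]-5-methoxybenzoyl chloride | ClC(=O)c1cc(OC)cc(OCc2ccccc2)c1C(=O)c1c(OCc2ccccc2)cc(C)cc1OCc1ccccc1 | intermediate
15 | 1-{3-(benzyloxy)-2-[2,6-bis(benzyloxy)-4-methylbenzoyl]-5-methoxyphenyl}-2-diazoethan-1-one | [N-]=[N+]=CC(=O)c1cc(OC)cc(OCc2ccccc2)c1C(=O)c1c(OCc2ccccc2)cc(C)cc1OCc1ccccc1 | intermediate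
16 | 2-bromo-1-fluoro-4-methoxybenzene | COc1ccc(F)c(Br)c1 | starting material
17 | (3-bromo-2-fluoro-5-methoxyphenyl)lithium | COc1cc(Br)c(F)c([Li])c1 | intermediate
18 | 3-bromo-2-fluoro-5-methoxybenzaldehyde | COc1cc(Br)c(F)c(C=O)c1 | intermediate
19 | methyl 2,6-dihydroxy-4-methylbenzoate | COC(=O)c1c(O)cc(C)cc1O | starting material
20 | methyl 2-(2-bromo-6-formyl-4-methoxyphenoxy)-6-hydroxy-4-methylbenzoate | COC(=O)c1c(O)cc(C)cc1Oc1c(Br)cc(OC)cc1C=O | intermediate
21 | methyl 2-[2-bromo-6-(formyloxy)-4-methoxyphenoxy]-6-hydroxy-4-methylbenzoate | COC(=O)c1c(O)cc(C)cc1Oc1c(Br)cc(OC)cc1OC=O | intermediate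
22 | methyl 2-(2-bromo-6-hydroxy-4-methoxyphenoxy)-6-hydroxy-4-methylbenzoate | COC(=O)c1c(O)cc(C)cc1Oc1c(O)cc(OC)cc1Br | intermediate
23 | methyl 2-(benzyloxy)-6-[2-(benzyloxy)-6-bromo-4-methoxyphenoxy]-4-methylbenzoate | COC(=O)c1c(OCc2ccccc2)cc(C)cc1Oc1c(OCc2ccccc2)cc(OC)cc1Br | intermediate
24 | pinacol boronate of 23 (Bpin in place of Br) | COC(=O)c1c(OCc2ccccc2)cc(C)cc1Oc1c(OCc2ccccc2)cc(OC)cc1B1OC(C)(C)C(C)(C)O1 | intermediate
25 | potassium trifluoroborate of 23 (BF3K in place of Br) | [K+].COC(=O)c1c(OCc2ccccc2)cc(C)cc1Oc1c(OCc2ccccc2)cc(OC)cc1[B-](F)(F)F | intermediate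
26 | aryldifluoroborane (BF2 in place of Br of 23) | COC(=O)c1c(OCc2ccccc2)cc(C)cc1Oc1c(OCc2ccccc2)cc(OC)cc1B(F)F | intermediate
27 | difluoroboron enolate of the ring B benzyl ring C ketone (enolate geometry not defined) | COC(=O)c1c(OCc2ccccc2)cc(C)cc1Oc1c(OCc2ccccc2)cc(OC)cc1C=C(OB(F)F)c1cc(OC)cc(OCc2ccccc2)c1C(=O)c1c(OCc2ccccc2)cc(C)cc1OCc1ccccc1 | intermediate
28 | 3-(difluoroboryloxy)-2,3-diarylindan-1-one (racemic, relative configuration not defined) | COC(=O)c1c(OCc2ccccc2)cc(C)cc1Oc1c(OCc2ccccc2)cc(OC)cc1C1C(=O)c2cc(OC)cc(OCc3ccccc3)c2C1(OB(F)F)c1c(OCc2ccccc2)cc(C)cc1OCc1ccccc1 | intermediate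
29 | pentabenzyl ether of ascomindone B | COC(=O)c1c(OCc2ccccc2)cc(C)cc1Oc1c(OCc2ccccc2)cc(OC)cc1C1=C(c2c(OCc3ccccc3)cc(C)cc2OCc2ccccc2)c2c(OCc3ccccc3)cc(OC)cc2C1=O | intermediate
30 | ascomindone B | COC(=O)c1c(O)cc(C)cc1Oc1c(O)cc(OC)cc1C1=C(c2c(O)cc(C)cc2O)c2c(O)cc(OC)cc2C1=O | target

**Step count and risks**

Total step count: 16.
Longest linear sequence: 9 steps (1, 2, 3, 5, 6, 7, 8, 15, 16).

Steps most likely to fail:

**Step 15.** The Lewis acid may trigger loss of N2 before the boron–carbon bond forms. This could happen by attack of the diazo carbon on the neighbouring ketone with aryl shift, or by capture of halide. The hindered ketone may also resist the aldol closure, so that the sequence stalls at the open-chain stage.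

The fallback uses known chemistry, sets out from 15 and returns at 29. Aqueous HBr in Et2O at 0 °C should convert the diazoketone into 2-bromo-1-{3-(benzyloxy)-2-[2,6-bis(benzyloxy)-4-methylbenzoyl]-5-methoxyphenyl}ethan-1-one F1. TsOH in refluxing toluene with removal of water should close ring D by acid-catalysed intramolecular aldol condensation to 4-(benzyloxy)-3-[2,6-bis(benzyloxy)-4-methylphenyl]-2-bromo-6-methoxy-1H-inden-1-one F2. Acid is chosen so that the halohydrin stage cannot close to an epoxide. A Suzuki–Miyaura coupling of F2 with boronate 24 (Pd(OAc)2, SPhos, K3PO4, toluene–H2O, 90 °C) then makes the same C2–ring B bond on the finished ring and gives 29.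

**Step 8.** The activated acid may close onto the neighbouring ketone to the cyclic pseudo chloride, which would divert diazomethane from the acyl carbon.

The fallback avoids any activated acid, sets out from ester 12 and returns at 15. Dimethylsulfoxonium methylide (Me3S(O)I, KOtBu, THF, reflux) should be acylated by the ester to give 1-{3-(benzyloxy)-2-[2,6-bis(benzyloxy)-4-methylbenzoyl]-5-methoxyphenyl}-2-(dimethyloxo-λ6-sulfanylidene)ethan-1-one F3. HBr should replace the sulfoxonium group and give the bromomethyl ketone F1 described above. N,N'-ditosylhydrazine and DBU in THF at 0 °C should turn F1 into diazoketone 15, because N-alkylation of the hydrazide anion is expected to outrun enolisation.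

**Step 5.** Regiocontrol may erode if the ester, rather than the twisted aryl ketone, steers the first bond of the cycloaddition.

The fallback leaves the ketone as the only acceptor on the alkyne, sets out from aldehyde 2, uses diene 9 and returns at acid 13.
- The lithium acetylide of tert-butyldimethyl(prop-2-yn-1-yloxy)silane (n-BuLi, THF, −78 °C) should add to 2 to give 1-[2,6-bis(benzyloxy)-4-methylphenyl]-4-[(tert-butyldimethylsilyl)oxy]but-2-yn-1-ol F4.
- Dess–Martin oxidation should give 1-[2,6-bis(benzyloxy)-4-methylphenyl]-4-[(tert-butyldimethylsilyl)oxy]but-2-yn-1-one F5.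
- Diels–Alder reaction with 9 (toluene, 110 °C, then silica gel) should give [2,6-bis(benzyloxy)-4-methylphenyl][2-({[tert-butyl(dimethyl)silyl]oxy}methyl)-6-hydroxy-4-methoxyphenyl]methanone F6.
- Benzylation (BnBr, K2CO3, DMF) should give [2-(benzyloxy)-6-({[tert-butyl(dimethyl)silyl]oxy}methyl)-4-methoxyphenyl][2,6-bis(benzyloxy)-4-methylphenyl]methanone F7.
- Bu4NF in THF should free [2-(benzyloxy)-6-(hydroxymethyl)-4-methoxyphenyl][2,6-bis(benzyloxy)-4-methylphenyl]methanone F8.
- TEMPO with PhI(OAc)2 in MeCN–H2O should oxidise F8 to acid 13.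

**Further compounds**

F1 | step 15 | 2-bromo-1-{3-(benzyloxy)-2-[2,6-bis(benzyloxy)-4-methylbenzoyl]-5-methoxyphenyl}ethan-1-one | BrCC(=O)c1cc(OC)cc(OCc2ccccc2)c1C(=O)c1c(OCc2ccccc2)cc(C)cc1OCc1ccccc1
F2 | step 15 | 4-(benzyloxy)-3-[2,6-bis(benzyloxy)-4-methylphenyl]-2-bromo-6-methoxy-1H-inden-1-one | BrC1=C(c2c(OCc3ccccc3)cc(C)cc2OCc2ccccc2)c2c(OCc3ccccc3)cc(OC)cc2C1=O
F3 | step 8 | 1-{3-(benzyloxy)-2-[2,6-bis(benzyloxy)-4-methylbenzoyl]-5-methoxyphenyl}-2-(dimethyloxo-λ6-sulfanylidene)ethan-1-one | CS(C)(=O)=CC(=O)c1cc(OC)cc(OCc2ccccc2)c1C(=O)c1c(OCc2ccccc2)cc(C)cc1OCc1ccccc1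
F4 | step 5 | 1-[2,6-bis(benzyloxy)-4-methylphenyl]-4-[(tert-butyldimethylsilyl)oxy]but-2-yn-1-ol (racemic) | CC(C)(C)[Si](C)(C)OCC#CC(O)c1c(OCc2ccccc2)cc(C)cc1OCc1ccccc1
F5 | step 5 | 1-[2,6-bis(benzyloxy)-4-methylphenyl]-4-[(tert-butyldimethylsilyl)oxy]but-2-yn-1-one | CC(C)(C)[Si](C)(C)OCC#CC(=O)c1c(OCc2ccccc2)cc(C)cc1OCc1ccccc1
F6 | step 5 | [2,6-bis(benzyloxy)-4-methylphenyl][2-({[tert-butyl(dimethyl)silyl]oxy}methyl)-6-hydroxy-4-methoxyphenyl]methanone | CC(C)(C)[Si](C)(C)OCc1cc(OC)cc(O)c1C(=O)c1c(OCc2ccccc2)cc(C)cc1OCc1ccccc1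
F7 | step 5 | [2-(benzyloxy)-6-({[tert-butyl(dimethyl)silyl]oxy}methyl)-4-methoxyphenyl][2,6-bis(benzyloxy)-4-methylphenyl]methanone | CC(C)(C)[Si](C)(C)OCc1cc(OC)cc(OCc2ccccc2)c1C(=O)c1c(OCc2ccccc2)cc(C)cc1OCc1ccccc1
F8 | step 5 | [2-(benzyloxy)-6-(hydroxymethyl)-4-methoxyphenyl][2,6-bis(benzyloxy)-4-methylphenyl]methanone | OCc1cc(OC)cc(OCc2ccccc2)c1C(=O)c1c(OCc2ccccc2)cc(C)cc1OCc1ccccc1
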